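**Strategy.** The carbocycle (C5–C10, elemane numbering) is disconnected across C8–C9 and C5–C10 into a C9=C10 dienophile and a C5=C6–C7=C8 diene. One catalytic asymmetric Diels–Alder reaction closes the ring and sets C5, C8 and the quaternary C10; it exploits the cis-1,4 relation of the C5 arm and the C8 oxygen and the unsubstituted C9 next to C10. The diene is a 1-silyloxy diene bearing both side arms. The dienophile is (E)-3-methyl-4-oxopent-2-enal: its formyl group on C9 steers regiochemistry and is excised afterwards, its acetyl group on C10 is the latent vinyl group. Hydroboration of the residual C6=C7 alkene then sets C6 and C7.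

Key step: step 5

Remark on locants: elemane numbering is used throughout (ring C5–C10 with C10 quaternary; C1=C2 vinyl; C3/C4/C15 the acrylic acid arm on C5; C11/C12/C13 the lactone arm on C7; C14 the methyl group); β is the face of the C14 methyl group.

Remark: step 5 is written for the enantiomer of the oxazaborolidinium ion that delivers 9, with the enal held as in the formyl C–H···O binding model; both mirror images of the catalyst are equally available.

**Step 1**
Reactants: 1 4-[(tert-butyldimethylsilyl)oxy]butanal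
Product: 2 4-[(tert-butyldimethylsilyl)oxy]-2-methylidenebutanal
Conditions: aq. CH2O (37%), pyrrolidine (10 mol%), EtCO2H (10 mol%), iPrOH, 45 °C
Reagents that add atoms: formaldehyde (C=O)
Why: Organocatalytic Mannich condensation and β-elimination (α-methylenation of an aldehyde), in which the enamine of 1 adds to the iminium ion of formaldehyde and the amine is then lost; no stereocentre is formed.

**Step 2**
Reactants: 2 4-[(tert-butyldimethylsilyl)oxy]-2-methylidenebutanal; 3 tert-butyl pent-4-enoate
Product: 4 tert-butyl (4E)-7-[(tert-butyldimethylsilyl)oxy]-5-formylhept-4-enoate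
Conditions: 3 (2.5 equiv), second-generation Hoveyda–Grubbs catalyst RuCl2(H2IMes)(=CH-C6H4-2-OiPr) (5 mol%), CH2Cl2, 40 °C
Reagents that add atoms: none
Why: Olefin cross-metathesis of a 2-substituted acrolein, which does not homodimerise, with a terminal alkene should give the trisubstituted (E)-enal; its geometry is inconsequential because this double bond becomes the central single bond of the diene.

**Step 3**
Reactants: 4 tert-butyl (4E)-7-[(tert-butyldimethylsilyl)oxy]-5-formylhept-4-enoate
Product: 5 tert-butyl (3E,5E)-6-[(tert-butyldimethylsilyl)oxy]-5-{2-[(tert-butyldimethylsilyl)oxy]ethyl}hexa-3,5-dienoate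
Conditions: TBSOTf (1.2 equiv), Et3N (2 equiv), Et2O, 0 °C
Reagents that add atoms: tert-butyldimethylsilyl triflate (CC(C)(C)[Si](C)(C)OS(=O)(=O)C(F)(F)F)
Why: Silyl dienol ether formation by O-silylation of the s-trans enal and γ-deprotonation at C5 should give the (E,E)-1-silyloxy diene, with the silyloxy group on C8 and the arm on C5 both on the outside of the diene.

**Step 4**
Reactants: 6 2,3-dimethylfuran
Product: 8 (2E)-3-methyl-4-oxopent-2-enal, via Z-enedicarbonyl isomer 7 (not isolated)
Conditions: NBS (1.05 equiv), NaHCO3, acetone–H2O, −15 °C; then pyridine (cat.), rt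
Reagents that add atoms: water (O)
Why: Oxidative ring opening of the furan (bromination at the free α-position, hydrolysis of the dihydrofuran) gives the (Z)-2-ene-1,4-dicarbonyl compound, which the base isomerises to the more stable (E)-isomer; the methyl-bearing α-carbon ends in the acetyl group and the free α-carbon in the formyl group.

**Step 5**
Reactants: 5 the silyloxy diene; 8 (2E)-3-methyl-4-oxopent-2-enal
Product: 9 tert-butyl 2-[6-acetyl-4-(TBS-oxy)-3-(2-TBS-oxyethyl)-5-formyl-6-methylcyclohex-2-en-1-yl]acetate (C5 arm, C8 silyloxy, C9 formyl and C10 methyl all β; acetyl α)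
Conditions: 3,3-diphenyl-1-(2-methylphenyl)tetrahydro-1H,3H-pyrrolo[1,2-c][1,3,2]oxazaborole (20 mol%, whichever enantiomer leads to 9), Tf2NH (18 mol%), CH2Cl2, −78 to −40 °C
Reagents that add atoms: none
Why: Normal-electron-demand Diels–Alder reaction, an asynchronous [4+2] cycloaddition in which the C5–C10 bond leads (as in a vinylogous Mukaiyama–Michael addition), between the electron-rich 1-silyloxy diene and the enal bound through its formyl oxygen to the chiral oxazaborolidinium ion; the closest known type is the oxazaborolidinium-catalysed cycloaddition of enals and 2-ene-1,4-dicarbonyl dienophiles with 1-oxygenated dienes. The six-membered carbocycle C5–C10 is closed by intermolecular [4+2] union of the C5=C6–C7=C8 unit with C9=C10, which leaves the C6=C7 double bond. C5 and C8 should come out cis because both diene termini carry their substituents on the outside of the (E,E)-diene; the C10 methyl should come out cis to them and the acetyl group trans because the catalyst-bound formyl group reacts endo and is cis to the methyl group in the (E)-dienophile; C9 (formyl cis to the C8 oxygen) is a temporary stereocentre. The absolute configuration is set by the catalyst, which shields one face of the coordinated s-trans enal. Regioselectivity is the critical demand: the silyloxy group makes C5 the nucleophilic diene terminus, and the Lewis acid on the formyl group (an aldehyde binds far better than the hindered methyl ketone) makes C10 the electrophilic carbon, so C5 joins C10 and C8 joins C9. The second carbonyl group lowers the LUMO enough for a trisubstituted dienophile to build the quaternary centre.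

**Step 6**
Reactants: 9 the keto aldehyde cycloadduct
Product: 10 tert-butyl 2-[6-acetyl-4-(TBS-oxy)-3-(2-TBS-oxyethyl)-6-methylcyclohex-2-en-1-yl]acetate
Conditions: RhCl(PPh3)3 (1.1 equiv), PhMe, 110 °C
Reagents that add atoms: none
Why: Tsuji–Wilkinson decarbonylation (oxidative addition of monovalent rhodium into the formyl C–H bond, CO extrusion, C–H reductive elimination) should replace the formyl group on C9 by hydrogen while ketone, esters and silyl ethers stay untouched; C9 ceases to be a stereocentre.

**Step 7**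
Reactants: 10 the cyclohexenyl methyl ketone
Product: 12 the C1/C6/C12 triol 8-silyl ether, via bis-silyl diol 11 (not isolated)
Conditions: BH3·THF (3 equiv), THF, 0 °C to rt; then H2O2, pH 7 phosphate buffer, 0 °C; then PPTS (cat.), MeOH, rt
Reagents that add atoms: hydrogen peroxide (OO)
Why: Hydroboration–oxidation should place boron on the less substituted C6 and add H and B syn from the α face, anti to the two β allylic substituents (C8 silyloxy and C5 arm), giving 6α-OH and 7α-H with the C7 arm β; the ketone is reduced in the same operation (C1 epimers, inconsequential), and acid-catalysed methanolysis then removes only the primary silyl ether.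

**Step 8**
Reactants: 12 the triol
Product: 14 tert-butyl 2-[6-acetyl-4-(TBS-oxy)-6-methyl-2-oxo-octahydro-1-benzofuran-7-yl]acetate, via hydroxy lactone 13 (not isolated)
Conditions: TEMPO (20 mol%), PhI(OAc)2 (2.5 equiv), CH2Cl2, rt; then Dess–Martin periodinane (1.5 equiv), rt
Reagents that add atoms: none
Why: Oxoammonium oxidation is selective for the primary alcohol, whose aldehyde is trapped by the adjacent 6α-OH as a five-membered lactol and oxidised on to the trans-fused γ-lactone (oxidative lactonisation of a 1,4-diol) while O8 is still silylated and cannot compete; the periodinane then oxidises the remaining C1 carbinol to the methyl ketone, which removes the unwanted C1 stereocentre.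

**Step 9**
Reactants: 14 the keto lactone
Product: 15 the enol triflate, tert-butyl 2-[4-(TBS-oxy)-6-methyl-2-oxo-6-(1-triflyloxyethenyl)octahydro-1-benzofuran-7-yl]acetate
Conditions: KHMDS (1.1 equiv), THF, −78 °C; then PhNTf2, −78 to 0 °C
Reagents that add atoms: N-phenylbis(trifluoromethanesulfonimide) (O=S(=O)(N(c1ccccc1)S(=O)(=O)C(F)(F)F)C(F)(F)F)
Why: Kinetic enolisation of the methyl ketone (more acidic than lactone and ester, and able to enolise only toward the methyl group because C10 is quaternary) followed by O-triflation should give the 1-substituted vinyl triflate.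

**Step 10**
Reactants: 15 the enol triflate
Product: 16 tert-butyl 2-[6-ethenyl-4-(TBS-oxy)-6-methyl-2-oxo-octahydro-1-benzofuran-7-yl]acetate
Conditions: Pd(OAc)2 (5 mol%), PPh3 (10 mol%), HCO2H, Bu3N, DMF, 60 °C
Reagents that add atoms: none
Why: Palladium-catalysed formate reduction of the enol triflate (oxidative addition to zerovalent palladium, formate exchange, decarboxylation, C–H reductive elimination) should deliver the vinyl group on C10 without touching lactone or ester.

**Step 11**
Reactants: 16 the vinyl lactone ester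
Product: 19 tert-butyl 2-[6-ethenyl-4-(TBS-oxy)-6-methyl-3-methylidene-2-oxo-octahydro-1-benzofuran-7-yl]prop-2-enoate, via bis-Mannich base 17 (not isolated), via bis-ammonium diiodide 18 (not isolated)
Conditions: LDA (2.5 equiv), THF, −78 °C; CH2=NMe2+ I− (3 equiv), −78 °C to rt; then MeI, MeOH, rt; then aq. NaHCO3, CH2Cl2, rt
Reagents that add atoms: dimethyl(methylidene)ammonium iodide (C=[N+](C)C.[I-])
Why: Double Mannich aminomethylation of the lactone and ester enolates, N-methylation and Hofmann-type β-elimination should install both exocyclic methylene groups (α-methylenation); the transient centres at C11 and C4 are destroyed and neither C7 nor C5 is an enolisable position.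

**Step 12**
Reactants: 19 the silyl ether
Product: 20 tert-butyl 2-[6-ethenyl-4-hydroxy-6-methyl-3-methylidene-2-oxo-octahydro-1-benzofuran-7-yl]prop-2-enoate
Conditions: HF·pyridine, THF, 0 °C to rt
Reagents that add atoms: none
Why: Fluoride cleavage of the secondary silyl ether under mildly acidic conditions should free the 8β-hydroxyl while avoiding alkoxide-induced migration of the lactone to O8 and conjugate addition to the methylene groups; the tert-butyl ester is retained.

**Step 13**
Reactants: 20 the 8β-alcohol; 21 angelic acid, (2Z)-2-methylbut-2-enoic acid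
Product: 22 the 8β-angelate tert-butyl ester
Conditions: 21, 2,4,6-Cl3C6H2COCl, Et3N, PhMe, rt; then 20, PhMe, 80 °C
Reagents that add atoms: none
Why: Yamaguchi-type esterification through the angelic 2,4,6-trichlorobenzoic mixed anhydride, run without a nucleophilic amine catalyst so that the (Z)-geometry of the acyl group is kept; O-acylation leaves the configuration at C8 untouched.

**Step 14**
Reactants: 22 the angelate tert-butyl ester
Product: 23 the target acid
Conditions: TFA, CH2Cl2, 0 °C
Reagents that add atoms: none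
Why: Acidolysis of the tert-butyl ester with loss of 2-methylpropene should liberate the carboxylic acid; lactone, angelate and the alkenes tolerate brief exposure to acid.

**Compound list**

1 | 4-[(tert-butyldimethylsilyl)oxy]butanal | O=CCCCO[Si](C)(C)C(C)(C)C | starting material
2 | 4-[(tert-butyldimethylsilyl)oxy]-2-methylidenebutanal | C=C(C=O)CCO[Si](C)(C)C(C)(C)C | intermediate
3 | tert-butyl pent-4-enoate | C=CCCC(=O)OC(C)(C)C | starting material
4 | tert-butyl (4E)-7-[(tert-butyldimethylsilyl)oxy]-5-formylhept-4-enoate | O=C/C(CCO[Si](C)(C)C(C)(C)C)=C/CCC(=O)OC(C)(C)C | intermediate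
5 | tert-butyl (3E,5E)-6-[(tert-butyldimethylsilyl)oxy]-5-{2-[(tert-butyldimethylsilyl)oxy]ethyl}hexa-3,5-dienoate | CC(C)(C)[Si](C)(C)O/C=C(\CCO[Si](C)(C)C(C)(C)C)/C=C/CC(=O)OC(C)(C)C | intermediate
6 | 2,3-dimethylfuran | Cc1occc1C | starting material
7 | (2Z)-3-methyl-4-oxopent-2-enal | CC(=O)/C(C)=C\C=O | intermediate (not isolated)
8 | (2E)-3-methyl-4-oxopent-2-enal | CC(=O)/C(C)=C/C=O | intermediate
9 | tert-butyl 2-[6-acetyl-4-(TBS-oxy)-3-(2-TBS-oxyethyl)-5-formyl-6-methylcyclohex-2-en-1-yl]acetate; C5 arm, 8-OTBS, 9-CHO and 10-Me all β, acetyl α | CC(=O)[C@]1(C)[C@@H](C=O)[C@@H](O[Si](C)(C)C(C)(C)C)C(CCO[Si](C)(C)C(C)(C)C)=C[C@H]1CC(=O)OC(C)(C)C | intermediate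
10 | tert-butyl 2-[6-acetyl-4-(TBS-oxy)-3-(2-TBS-oxyethyl)-6-methylcyclohex-2-en-1-yl]acetate; C5 arm, 8-OTBS and 10-Me β | CC(=O)[C@]1(C)C[C@@H](O[Si](C)(C)C(C)(C)C)C(CCO[Si](C)(C)C(C)(C)C)=C[C@H]1CC(=O)OC(C)(C)C | intermediate
11 | tert-butyl 2-[4-(TBS-oxy)-3-(2-TBS-oxyethyl)-2-hydroxy-6-(1-hydroxyethyl)-6-methylcyclohexyl]acetate; 5β arm, 6α-OH, 7β arm, 8β-OTBS, 10β-Me, C1 epimers | CC(O)[C@]1(C)C[C@@H](O[Si](C)(C)C(C)(C)C)[C@@H](CCO[Si](C)(C)C(C)(C)C)[C@H](O)[C@H]1CC(=O)OC(C)(C)C | intermediate (not isolated)
12 | tert-butyl 2-[4-(TBS-oxy)-2-hydroxy-6-(1-hydroxyethyl)-3-(2-hydroxyethyl)-6-methylcyclohexyl]acetate; same configuration as 11 | CC(O)[C@]1(C)C[C@@H](O[Si](C)(C)C(C)(C)C)[C@@H](CCO)[C@H](O)[C@H]1CC(=O)OC(C)(C)C | intermediate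
13 | tert-butyl 2-[4-(TBS-oxy)-6-(1-hydroxyethyl)-6-methyl-2-oxo-octahydro-1-benzofuran-7-yl]acetate; trans-fused 6α,12-lactone, 8β-OTBS, 10β-Me, 5β arm, C1 epimers | CC(O)[C@]1(C)C[C@@H](O[Si](C)(C)C(C)(C)C)[C@H]2CC(=O)O[C@@H]2[C@H]1CC(=O)OC(C)(C)C | intermediate (not isolated)
14 | tert-butyl 2-[6-acetyl-4-(TBS-oxy)-6-methyl-2-oxo-octahydro-1-benzofuran-7-yl]acetate; configuration as 13 | CC(=O)[C@]1(C)C[C@@H](O[Si](C)(C)C(C)(C)C)[C@H]2CC(=O)O[C@@H]2[C@H]1CC(=O)OC(C)(C)C | intermediate
15 | tert-butyl 2-[4-(TBS-oxy)-6-methyl-2-oxo-6-{1-[(trifluoromethanesulfonyl)oxy]ethenyl}octahydro-1-benzofuran-7-yl]acetate | C=C(OS(=O)(=O)C(F)(F)F)[C@]1(C)C[C@@H](O[Si](C)(C)C(C)(C)C)[C@H]2CC(=O)O[C@@H]2[C@H]1CC(=O)OC(C)(C)C | intermediate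
16 | tert-butyl 2-[6-ethenyl-4-(TBS-oxy)-6-methyl-2-oxo-octahydro-1-benzofuran-7-yl]acetate; 10α-vinyl, 10β-Me | C=C[C@]1(C)C[C@@H](O[Si](C)(C)C(C)(C)C)[C@H]2CC(=O)O[C@@H]2[C@H]1CC(=O)OC(C)(C)C | intermediate
17 | bis(dimethylaminomethyl) derivative of 16 at C11 and C4 | C=C[C@]1(C)C[C@@H](O[Si](C)(C)C(C)(C)C)[C@H]2C(CN(C)C)C(=O)O[C@@H]2[C@H]1C(CN(C)C)C(=O)OC(C)(C)C | intermediate (not isolated)
18 | bis(trimethylammoniomethyl) diiodide derived from 17 | C=C[C@]1(C)C[C@@H](O[Si](C)(C)C(C)(C)C)[C@H]2C(C[N+](C)(C)C)C(=O)O[C@@H]2[C@H]1C(C[N+](C)(C)C)C(=O)OC(C)(C)C.[I-].[I-] | intermediate (not isolated)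
19 | tert-butyl 2-[6-ethenyl-4-(TBS-oxy)-6-methyl-3-methylidene-2-oxo-octahydro-1-benzofuran-7-yl]prop-2-enoate | C=C[C@]1(C)C[C@@H](O[Si](C)(C)C(C)(C)C)[C@H]2C(=C)C(=O)O[C@@H]2[C@H]1C(=C)C(=O)OC(C)(C)C | intermediate
20 | tert-butyl 2-[6-ethenyl-4-hydroxy-6-methyl-3-methylidene-2-oxo-octahydro-1-benzofuran-7-yl]prop-2-enoate; 8β-OH | C=C[C@]1(C)C[C@@H](O)[C@H]2C(=C)C(=O)O[C@@H]2[C@H]1C(=C)C(=O)OC(C)(C)C | intermediate
21 | angelic acid, (2Z)-2-methylbut-2-enoic acid | C/C=C(/C)C(=O)O | starting material
22 | tert-butyl 2-[6-ethenyl-6-methyl-3-methylidene-4-{[(2Z)-2-methylbut-2-enoyl]oxy}-2-oxo-octahydro-1-benzofuran-7-yl]prop-2-enoate | C=C[C@]1(C)C[C@@H](OC(=O)/C(C)=C\C)[C@H]2C(=C)C(=O)O[C@@H]2[C@H]1C(=C)C(=O)OC(C)(C)C | intermediate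
23 | 2-[(3aR,4R,6S,7R,7aR)-6-ethenyl-6-methyl-3-methylidene-4-{[(2Z)-2-methylbut-2-enoyl]oxy}-2-oxo-octahydro-1-benzofuran-7-yl]prop-2-enoic acid (CNP0256928.2) | C=C[C@]1(C)C[C@@H](OC(=O)/C(C)=C\C)[C@H]2C(=C)C(=O)O[C@@H]2[C@H]1C(=C)C(=O)O | target

**Step count.** Total: 14 steps. Longest linear sequence: 13 steps (steps 1–3 and 5–14, from 1 to 23); step 4 is the one-step convergent branch.

**Steps most likely to fail**

Step 5 (key cycloaddition). The Lewis acid may bind the ketone instead of the formyl group and so reverse the regiochemistry. The formyl C=O may react itself with the electron-rich diene (hetero-Diels–Alder or aldol addition). The trisubstituted dienophile may react so slowly that the diene is protodesilylated first. Facial or endo selectivity may be poor. Fallback, setting out from 8 (with diene 5) and returning at 9: aldehyde 8 would be oxidised (NaClO2, NaH2PO4, 2-methylbut-2-ene) to (2E)-3-methyl-4-oxopent-2-enoic acid F1, which is coupled (pivaloyl chloride, Et3N; then the lithium salt of (S)-4-benzyloxazolidin-2-one) to the imide F2. Cycloaddition of F2 with diene 5 promoted by Et2AlCl at −78 °C would give the imide cycloadduct F3; two-point chelation of the imide fixes the activated carbonyl on C9, and the benzyl group shields one face of the s-cis enoyl unit, so the diene should add to the opposite face. LiBH4 then removes the auxiliary and reduces the ketone to the diol F4, and Dess–Martin oxidation of both carbinols returns keto aldehyde 9.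

Step 6 (decarbonylation). At 110 °C the β-silyloxy aldehyde may lose silanol by β-elimination, or the ring alkene may migrate on rhodium, before CO extrusion is complete. Fallback, from 9 back to 10: Pinnick oxidation of 9 gives the carboxylic acid F5, which is converted (DCC, N-hydroxypyridine-2-thione) into the thiohydroxamate ester F6; photolysis with t-BuSH (Barton reductive decarboxylation) replaces the carboxyl group by hydrogen through the C9 radical and returns 10.

Step 13 (angeloylation). Acylation of the hindered axial 8β-hydroxyl may be slow, and prolonged heating with amine may isomerise the angeloyl unit to the (E)-isomer or let the lactone migrate to O8. Fallback, from 20 back to 22: alcohol 20 is esterified under neutral carbodiimide conditions with 2-(diphenoxyphosphoryl)propanoic acid to the phosphonate ester F7; a Z-selective Horner–Wadsworth–Emmons reaction with acetaldehyde (NaI, DBU, THF, −78 to 0 °C) then builds the (Z)-2-methylbut-2-enoate on the molecule and returns 22.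

**Further compounds**

F1 | step 5 | (2E)-3-methyl-4-oxopent-2-enoic acid | CC(=O)/C(C)=C/C(=O)O
F2 | step 5 | (4S)-4-benzyl-3-[(2E)-3-methyl-4-oxopent-2-enoyl]oxazolidin-2-one | CC(=O)/C(C)=C/C(=O)N1[C@@H](Cc2ccccc2)COC1=O
F3 | step 5 | imide cycloadduct (9 with the formyl group replaced by the N-acyl oxazolidinone) | CC(=O)[C@]1(C)[C@@H](C(=O)N2[C@@H](Cc3ccccc3)COC2=O)[C@@H](O[Si](C)(C)C(C)(C)C)C(CCO[Si](C)(C)C(C)(C)C)=C[C@H]1CC(=O)OC(C)(C)C
F4 | step 5 | diol (C9 hydroxymethyl, C1 carbinol) | CC(O)[C@]1(C)[C@@H](CO)[C@@H](O[Si](C)(C)C(C)(C)C)C(CCO[Si](C)(C)C(C)(C)C)=C[C@H]1CC(=O)OC(C)(C)C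
F5 | step 6 | C9 carboxylic acid from 9 | CC(=O)[C@]1(C)[C@@H](C(=O)O)[C@@H](O[Si](C)(C)C(C)(C)C)C(CCO[Si](C)(C)C(C)(C)C)=C[C@H]1CC(=O)OC(C)(C)C
F6 | step 6 | 2-thioxopyridin-1(2H)-yl ester of F5 | CC(=O)[C@]1(C)[C@@H](C(=O)On2ccccc2=S)[C@@H](O[Si](C)(C)C(C)(C)C)C(CCO[Si](C)(C)C(C)(C)C)=C[C@H]1CC(=O)OC(C)(C)C
F7 | step 13 | 8β-[2-(diphenoxyphosphoryl)propanoate] of 20 | C=C[C@]1(C)C[C@@H](OC(=O)C(C)P(=O)(Oc3ccccc3)Oc3ccccc3)[C@H]2C(=C)C(=O)O[C@@H]2[C@H]1C(=C)C(=O)OC(C)(C)C
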